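(Readings and results are calculated for substances that don't exist; scatter was added.)

It is tempting to read the share of other capture product as a fixed property of this chemistry. It read 64.7% in the spring run and 45.2% in the winter run, and those recipes part in the first nucleophile, 0.74 equiv against 1.7 equiv.

| flask | starting material | first nucleophile | second nucleophile | protic impurity | remark | time |
|---|---|---|---|---|---|---|
| spring | 0.13 M | 0.74 equiv | 1 equiv | 0.013 M | run made earlier |  |
| winter | 0.13 M | 1.7 equiv | 1 equiv | 0.013 M | run made earlier |  |
| flask | 0.13 M | 1.10 equiv | 1.00 equiv | 0.0130 M |  | 10 d |

| run | time / d | other capture product / % | target / % | starting material / % |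
|---|---|---|---|---|
| spring | 2.08 | 54.5 | 30.0 | 0.9 |
| spring | 4.00 | 55.4 | 30.2 | 0.3 |
| spring | 6.00 | 55.5 | 29.4 | 0.2 |
| spring | 8.00 | 55.4 | 30.0 | 0 |
| winter | 1.04 | 34.7 | 41.9 | 10.5 |
| winter | 3.00 | 39.2 | 47.6 | 0 |
| winter | 5.00 | 39.4 | 47.4 | 0.1 |
| winter | 8.00 | 39.7 | 46.2 | 0 |

(readings scatter by 0.3 percentage points)

- share of other capture product in other capture product plus target at 30 min
- share of other capture product in other capture product plus target at 10 d

- the analysis behind the earlier runs scatters by 0.3 percentage points, standard deviation

We turn the settings in order. First nucleophile: if both nucleophiles compete for one species, the log of the fraction of second nucleophile left, over the log of the fraction of first nucleophile left, should hold constant. We count each nucleophile's use as its product. Spring gives 1.54 at 4.00 d and winter 1.51 at 3.00 d. We carry their mean, the selectivity factor 1.53.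

Second nucleophile: no run turned it. With charges barely moved, the share is the factor times its charge, over that plus the first nucleophile's charge. Our reckoning for this flask gives 58.1% at 30 min. It should sink later, since the factor exceeds one.

Protic impurity: both runs held it at 10.0% of the starting material, so comparing them does not turn this setting.

The forecast gives 58.8% at 30 min, above ours, and 55.9% at 10 d. Its ground: “Treat the two captures as parallel competition for the starting material”.

The flask gives 57.5% at 30 min and 56.5% at 10 d, so the forecast stands.

    starting material → intermediate (k = 0.0851 h⁻¹)
    first nucleophile + intermediate → target (k = 415 L mol⁻¹ h⁻¹)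
    second nucleophile + intermediate → other capture product (k = 621 L mol⁻¹ h⁻¹)
    intermediate → solvolysis product (k = 3.88 h⁻¹)
    starting material + protic impurity → quenched substrate (k = 33.8 L mol⁻¹ h⁻¹)
    target → over-reaction product (k = 2.34 × 10⁻⁴ h⁻¹)

In this flask, by 1.00 d the starting material was down to 11.6%, with 42.1% other capture product, 33.5% target and 10.0% quenched substrate. At 10.0 d target stood at 36.9% and over-reaction product at 2.02%, the target's half-life on that path being 120 d, long against 10 d. With 65% of its charge of first nucleophile left and 1.00 equiv of second nucleophile charged, the factor puts other capture product at 48.3%; the flask holds 48.0%. For the same flask with 1.70 equiv of second nucleophile, the factor gives a share of 70.2% at 30 min. The computed share is 69.8%.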